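Ring A (C4a–C5–C6–C7–C8–C8a) is a hexasubstituted phloroglucinol whose three oxygens (O1, 5-O, 7-O) and two different five-carbon chains (C6 prenyl, C8 (R)-2-hydroxy-3-methylbut-3-enyl) all have to be differentiated. It is therefore built rather than substituted: a 3-methoxy-4-prenylcyclobutenone and a chiral triisopropylsiloxyalkyne carrying the silyl-protected (R)-carbinol are fused thermally, forming C7–C8 and C4a–C8a and closing ring A in one operation, with each oxygen masked differently and C4a–H as the only free position. Bromination at C4a, acylation with the ring B arylacetic Weinreb amide, aminomethylenation, fluoride-triggered closure of ring C and chelation-controlled 5-O-demethylation complete the isoflavone.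

Key step: step 7

Remark: the O5 mask is a methyl ether, because it must leave last by iodide attack inside a magnesium chelate with the C4 carbonyl, which is much faster at methyl than at a higher alkyl group; methoxyacetylene is not a stock item and is made in step 1.
Remark: the (R)-configured phosphoric acid is assumed to deliver the (R)-alcohol in step 4 by re-face attack; if Mosher analysis showed the opposite sense, the enantiomeric acid would be used.

Step 1
Reactants: 1 2-chloro-1,1-dimethoxyethane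
Product: 3 methoxyacetylene, via sodium methoxyacetylide 2 (not isolated)
Conditions: NaNH2 (3 equiv), liquid NH3, −33 °C; cold H2O quench; product distilled into a −78 °C trap and kept as a cold CH2Cl2 solution
Reagents that add atoms: none
Why: Sodium amide effects the twofold elimination (HCl and methanol) of the β-chloro acetal to the sodium alkynyl ether, which water protonates, the classical amide-base synthesis of 1-alkoxyalkynes.

Step 2
Reactants: 4 5-methylhex-4-enoic acid
Product: 5 5-methylhex-4-enoyl chloride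
Conditions: (COCl)2 (1.2 equiv), cat. N,N-dimethylformamide, CH2Cl2, 0 °C to rt; volatiles removed, crude chloride used at once
Reagents that add atoms: oxalyl chloride, O=C(Cl)C(=O)Cl
Why: Acid chloride formation through the Vilsmeier-type chloroiminium species is neutral and cold enough to leave the trisubstituted alkene untouched.

Step 3
Reactants: 5 5-methylhex-4-enoyl chloride; 3 methoxyacetylene
Product: 7 3-methoxy-4-(3-methylbut-2-en-1-yl)cyclobut-2-en-1-one, via prenylketene 6 (not isolated)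
Conditions: 5 added slowly to 3 (2.5 equiv) and Et3N (1.3 equiv), CH2Cl2, 0 °C, closed vessel, then rt
Reagents that add atoms: none
Why: Triethylamine dehydrochlorinates 5 to the aldoketene, which the excess ynol ether traps in a regioselective ketene–alkoxyalkyne [2+2] cycloaddition (the unsubstituted, nucleophilic alkyne carbon bonds to the ketene carbonyl carbon), giving the 3-alkoxy-4-alkylcyclobutenone as a racemate whose C4 centre is destroyed in step 7.

Step 4
Reactants: 8 methacrolein; 9 allenylboronic acid pinacol ester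
Product: 11 (3R)-2-methylhex-1-en-5-yn-3-ol, via borate ester 10 (not isolated)
Conditions: (R)-3,3'-bis(2,4,6-triisopropylphenyl)-1,1'-binaphthalene-2,2'-diyl hydrogen phosphate (5 mol %), 4 Å molecular sieves, toluene, −20 °C; aqueous work-up
Reagents that add atoms: none
Why: Chiral phosphoric acid-catalysed allenylboration (asymmetric propargylation) proceeds by SE2' transfer through a closed six-membered transition state in which the acid hydrogen-bonds the boronate oxygen and the formyl hydrogen, so the (R)-acid should direct the propargyl group to the re face of the enal and set C3 as R, to be confirmed by Mosher ester analysis.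

Step 5
Reactants: 11 (3R)-2-methylhex-1-en-5-yn-3-ol
Product: 12 tert-butyldimethyl{[(3R)-2-methylhex-1-en-5-yn-3-yl]oxy}silane
Conditions: t-BuMe2SiCl, imidazole, N,N-dimethylformamide, rt
Reagents that add atoms: tert-butyldimethylsilyl chloride, CC(C)(C)[Si](C)(C)Cl
Why: Imidazole-promoted silylation of the secondary alcohol should give an ether that survives the organolithium, peroxide and thermal steps that follow.

Step 6
Reactants: 12 tert-butyldimethyl{[(3R)-2-methylhex-1-en-5-yn-3-yl]oxy}silane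
Product: 15 tert-butyldimethylsilyl ether of (3R)-2-methyl-6-(triisopropylsilyloxy)hex-1-en-5-yn-3-ol, via lithium acetylide 13 (not isolated), via lithium ynolate 14 (not isolated)
Conditions: n-BuLi, THF, −78 °C; LiOOt-Bu (from t-BuOOH and LiN(SiMe3)2, THF), −78 to 0 °C; i-Pr3SiOTf, −78 to 0 °C; chromatography on Et3N-deactivated silica
Reagents that add atoms: lithium tert-butyl peroxide, CC(C)(C)OO[Li]; triisopropylsilyl triflate, CC(C)[Si](C(C)C)(C(C)C)OS(=O)(=O)C(F)(F)F
Why: The lithium acetylide attacks the electrophilic oxygen of the lithium peroxide to give the lithium ynolate (acetylide oxidation), which the bulky silyl triflate traps on oxygen as the triisopropylsiloxyalkyne, the stereocentre not being involved.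

Step 7
Reactants: 7 3-methoxy-4-(3-methylbut-2-en-1-yl)cyclobut-2-en-1-one; 15 tert-butyldimethylsilyl ether of (3R)-2-methyl-6-(triisopropylsilyloxy)hex-1-en-5-yn-3-ol
Product: 20 2-[(2R)-2-(tert-butyldimethylsilyloxy)-3-methylbut-3-en-1-yl]-5-methoxy-6-(3-methylbut-2-en-1-yl)-3-(triisopropylsilyloxy)phenol, via vinylketene 16 (not isolated), via vinylcyclobutenone 17 (not isolated), via dienylketene 18 (not isolated), via cyclohexadienone 19 (not isolated)
Conditions: 7 (1.3 equiv), 15 (1.0 equiv), toluene (0.3 M), argon, sealed tube, 80 °C then 110 °C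
Reagents that add atoms: none
Why: Thermal four-electron electrocyclic opening of 7 should give vinylketene 16, whose ketene C=C adds [2+2] to the siloxyalkyne to give 4-alkenylcyclobutenone 17; a second four-electron opening gives dienylketene 18, which closes to cyclohexadienone 19 and tautomerises to phenol 20. This is the Danheiser cyclobutenone–alkyne benzannulation, applied here to a 3-alkoxy-4-alkylcyclobutenone and a siloxyalkyne. Ring A is closed by thermal disrotatory 6π electrocyclisation of 18 (ketene carbon to the prenyl-bearing terminus, the C6–C7 bond), after the [2+2] has made the two new skeletal bonds C7–C8 and C4a–C8a. No stereocentre is created in 20, since the sp3 ring carbons of 17 and 19 are lost on aromatisation and the silyl-protected carbinol centre of the C8 chain is a remote bystander. The one selectivity needed is the orientation of the ketene–alkyne [2+2], secured by the polarisation of the siloxyalkyne: its nucleophilic alkyl-bearing carbon bonds to the electrophilic ketene carbonyl carbon, which places the chiral chain between the free 7-OH and the silyloxy carbon and leaves 7-OH free, O1 silylated, O5 methylated and hydrogen only at C4a.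

Step 8
Reactants: 20 2-[(2R)-2-(tert-butyldimethylsilyloxy)-3-methylbut-3-en-1-yl]-5-methoxy-6-(3-methylbut-2-en-1-yl)-3-(triisopropylsilyloxy)phenol
Product: 21 1-methoxy-2-(3-methylbut-2-en-1-yl)-3-(tert-butyldimethylsilyloxy)-4-[(2R)-2-(tert-butyldimethylsilyloxy)-3-methylbut-3-en-1-yl]-5-(triisopropylsilyloxy)benzene
Conditions: t-BuMe2SiOTf, 2,6-lutidine, CH2Cl2, 0 °C
Reagents that add atoms: tert-butyldimethylsilyl triflate, CC(C)(C)[Si](C)(C)OS(=O)(=O)C(F)(F)F
Why: Silyl triflate with a hindered pyridine base silylates the di-ortho-substituted 7-OH, which would otherwise capture a bromonium ion on the neighbouring prenyl group in step 9 and quench the aryllithium in step 12.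

Step 9
Reactants: 21 1-methoxy-2-(3-methylbut-2-en-1-yl)-3-(tert-butyldimethylsilyloxy)-4-[(2R)-2-(tert-butyldimethylsilyloxy)-3-methylbut-3-en-1-yl]-5-(triisopropylsilyloxy)benzene
Product: 22 1-bromo-2-methoxy-3-(3-methylbut-2-en-1-yl)-4-(tert-butyldimethylsilyloxy)-5-[(2R)-2-(tert-butyldimethylsilyloxy)-3-methylbut-3-en-1-yl]-6-(triisopropylsilyloxy)benzene
Conditions: N-bromosuccinimide (1.0 equiv), CH2Cl2, −40 to 0 °C, dark
Reagents that add atoms: N-bromosuccinimide, O=C1CCC(=O)N1Br
Why: Electrophilic aromatic bromination should occur at C4a, the only unsubstituted ring carbon, which is activated by two ortho and one para oxygen donors and is therefore far more nucleophilic than the alkenes in a cold, aprotic, non-nucleophilic medium.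

Step 10
Reactants: 23 3,4-dihydroxyphenylacetic acid
Product: 24 2-(3,4-dihydroxyphenyl)-N-methoxy-N-methylacetamide
Conditions: MeNHOMe·HCl, N-(3-dimethylaminopropyl)-N'-ethylcarbodiimide hydrochloride, 1-hydroxybenzotriazole (cat.), N-methylmorpholine, CH2Cl2/N,N-dimethylformamide, 0 °C to rt, argon
Reagents that add atoms: N,O-dimethylhydroxylamine hydrochloride, CNOC.Cl
Why: Carbodiimide/hydroxybenzotriazole amide coupling, in which the amine outcompetes the catechol hydroxyls for the active ester, should give the Weinreb amide.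

Step 11
Reactants: 24 2-(3,4-dihydroxyphenyl)-N-methoxy-N-methylacetamide
Product: 25 2-[3,4-bis(tert-butyldimethylsilyloxy)phenyl]-N-methoxy-N-methylacetamide
Conditions: t-BuMe2SiCl (2.4 equiv), imidazole, N,N-dimethylformamide, rt
Reagents that add atoms: tert-butyldimethylsilyl chloride, CC(C)(C)[Si](C)(C)Cl
Why: Imidazole-promoted silylation of both phenols gives fluoride-labile protection that tolerates the aryllithium of step 12.

Step 12
Reactants: 22 1-bromo-2-methoxy-3-(3-methylbut-2-en-1-yl)-4-(tert-butyldimethylsilyloxy)-5-[(2R)-2-(tert-butyldimethylsilyloxy)-3-methylbut-3-en-1-yl]-6-(triisopropylsilyloxy)benzene; 25 2-[3,4-bis(tert-butyldimethylsilyloxy)phenyl]-N-methoxy-N-methylacetamide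
Product: 27 1-{3-[(2R)-2-(tert-butyldimethylsilyloxy)-3-methylbut-3-en-1-yl]-4-(tert-butyldimethylsilyloxy)-6-methoxy-5-(3-methylbut-2-en-1-yl)-2-(triisopropylsilyloxy)phenyl}-2-[3,4-bis(tert-butyldimethylsilyloxy)phenyl]ethan-1-one, via aryllithium 26 (not isolated)
Conditions: t-BuLi (2.0 equiv), Et2O, −78 °C; then 25 in THF, −78 to −40 °C; aq. NH4Cl
Reagents that add atoms: none
Why: Bromine–lithium exchange followed by Weinreb ketone synthesis, in which the N-methoxy-N-methylamide acylates the aryllithium once only, should give the deoxybenzoin, and holding the aryllithium at −78 °C suppresses 1,3 oxygen-to-carbon migration of the bulky triisopropylsilyl group.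

Step 13
Reactants: 27 1-{3-[(2R)-2-(tert-butyldimethylsilyloxy)-3-methylbut-3-en-1-yl]-4-(tert-butyldimethylsilyloxy)-6-methoxy-5-(3-methylbut-2-en-1-yl)-2-(triisopropylsilyloxy)phenyl}-2-[3,4-bis(tert-butyldimethylsilyloxy)phenyl]ethan-1-one
Product: 28 (2E)-1-{3-[(2R)-2-(tert-butyldimethylsilyloxy)-3-methylbut-3-en-1-yl]-4-(tert-butyldimethylsilyloxy)-6-methoxy-5-(3-methylbut-2-en-1-yl)-2-(triisopropylsilyloxy)phenyl}-2-[3,4-bis(tert-butyldimethylsilyloxy)phenyl]-3-(dimethylamino)prop-2-en-1-one
Conditions: t-BuOCH(NMe2)2 (3 equiv), toluene, 70 °C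
Reagents that add atoms: tert-butoxybis(dimethylamino)methane, CC(C)(C)OC(N(C)C)N(C)C
Why: Aminomethylenation of the doubly activated benzylic methylene by Bredereck's reagent should give the enaminone under aprotic conditions without a methyl donor, so that a silyl ether cleaved by alkoxide cannot be turned into a methyl ether (the enaminone geometry is of no consequence).

Step 14
Reactants: 28 (2E)-1-{3-[(2R)-2-(tert-butyldimethylsilyloxy)-3-methylbut-3-en-1-yl]-4-(tert-butyldimethylsilyloxy)-6-methoxy-5-(3-methylbut-2-en-1-yl)-2-(triisopropylsilyloxy)phenyl}-2-[3,4-bis(tert-butyldimethylsilyloxy)phenyl]-3-(dimethylamino)prop-2-en-1-one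
Product: 30 3-(3,4-dihydroxyphenyl)-7-hydroxy-8-[(2R)-2-hydroxy-3-methylbut-3-en-1-yl]-5-methoxy-6-(3-methylbut-2-en-1-yl)-4H-chromen-4-one, via pentahydroxy enaminone 29 (not isolated)
Conditions: Bu4NF (7 equiv), THF, argon, 0 °C to rt; then AcOH, 45 °C
Reagents that add atoms: none
Why: Fluoride cleaves all five silyl ethers, and the freed O1 hydroxyl at C8a (the only phenol ortho to the ketone, since O5 is a methyl ether) adds to the enaminone β-carbon and expels dimethylamine under mild acid (conjugate addition–elimination), closing ring C as in the deoxybenzoin synthesis of isoflavones.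

Step 15
Reactants: 30 3-(3,4-dihydroxyphenyl)-7-hydroxy-8-[(2R)-2-hydroxy-3-methylbut-3-en-1-yl]-5-methoxy-6-(3-methylbut-2-en-1-yl)-4H-chromen-4-one
Product: 31 3-(3,4-dihydroxyphenyl)-5,7-dihydroxy-8-[(2R)-2-hydroxy-3-methylbut-3-en-1-yl]-6-(3-methylbut-2-en-1-yl)-4H-chromen-4-one
Conditions: MgI2·OEt2 (8 equiv), THF, 60 °C, argon; aq. NH4Cl/Na2S2O3
Reagents that add atoms: none
Why: In this chelation-controlled demethylation magnesium binds the C4 carbonyl and the peri 5-methoxy oxygen and iodide removes the methyl group by SN2, a method known to spare prenyl groups in 5-methoxy prenylflavonoids, and no other alkyl ether is present while the stereocentre is untouched.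

Compound list
1 | 2-chloro-1,1-dimethoxyethane (chloroacetaldehyde dimethyl acetal) | COC(CCl)OC | starting material
2 | sodium methoxyacetylide (not isolated) | COC#C[Na] | intermediate
3 | methoxyacetylene | COC#C | intermediate
4 | 5-methylhex-4-enoic acid | CC(C)=CCCC(=O)O | starting material
5 | 5-methylhex-4-enoyl chloride | CC(C)=CCCC(=O)Cl | intermediate
6 | prenylketene, 5-methylhexa-1,4-dien-1-one (not isolated) | CC(C)=CCC=C=O | intermediate
7 | 3-methoxy-4-(3-methylbut-2-en-1-yl)cyclobut-2-en-1-one (racemic at C4) | COC1=CC(=O)C1CC=C(C)C | intermediate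
8 | methacrolein | C=C(C)C=O | starting material
9 | allenylboronic acid pinacol ester | C=C=CB1OC(C)(C)C(C)(C)O1 | starting material
10 | 4,4,5,5-tetramethyl-2-{[(3R)-2-methylhex-1-en-5-yn-3-yl]oxy}-1,3,2-dioxaborolane (not isolated) | C=C(C)[C@H](OB1OC(C)(C)C(C)(C)O1)CC#C | intermediate
11 | (3R)-2-methylhex-1-en-5-yn-3-ol | C=C(C)[C@H](O)CC#C | intermediate
12 | tert-butyldimethyl{[(3R)-2-methylhex-1-en-5-yn-3-yl]oxy}silane | C=C(C)[C@H](O[Si](C)(C)C(C)(C)C)CC#C | intermediate
13 | lithium acetylide of 12 (not isolated) | C=C(C)[C@H](O[Si](C)(C)C(C)(C)C)CC#C[Li] | intermediate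
14 | lithium ynolate, lithium (4R)-4-(tert-butyldimethylsilyloxy)-5-methylhex-5-en-1-yn-1-olate (not isolated) | C=C(C)[C@H](O[Si](C)(C)C(C)(C)C)CC#CO[Li] | intermediate
15 | tert-butyldimethylsilyl ether of (3R)-2-methyl-6-(triisopropylsilyloxy)hex-1-en-5-yn-3-ol | C=C(C)[C@H](O[Si](C)(C)C(C)(C)C)CC#CO[Si](C(C)C)(C(C)C)C(C)C | intermediate
16 | (3Z)-3-methoxy-7-methylocta-1,3,6-trien-1-one, vinylketene (not isolated) | O=C=C/C(OC)=C/CC=C(C)C | intermediate
17 | 2-[(2R)-2-(tert-butyldimethylsilyloxy)-3-methylbut-3-en-1-yl]-4-[(1Z)-1-methoxy-5-methylhexa-1,4-dien-1-yl]-3-(triisopropylsilyloxy)cyclobut-2-en-1-one (C4 epimers, not isolated) | C=C(C)[C@H](O[Si](C)(C)C(C)(C)C)CC1=C(O[Si](C(C)C)(C(C)C)C(C)C)C(/C(OC)=C/CC=C(C)C)C1=O | intermediate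
18 | (3E,5Z)-2-[(2R)-2-(tert-butyldimethylsilyloxy)-3-methylbut-3-en-1-yl]-5-methoxy-9-methyl-3-(triisopropylsilyloxy)deca-1,3,5,8-tetraen-1-one, dienylketene (not isolated) | C=C(C)[C@H](O[Si](C)(C)C(C)(C)C)CC(=C=O)/C(O[Si](C(C)C)(C(C)C)C(C)C)=C\C(OC)=C\CC=C(C)C | intermediate
19 | 2-[(2R)-2-(tert-butyldimethylsilyloxy)-3-methylbut-3-en-1-yl]-5-methoxy-6-(3-methylbut-2-en-1-yl)-3-(triisopropylsilyloxy)cyclohexa-2,4-dien-1-one (C6 epimers, not isolated) | C=C(C)[C@H](O[Si](C)(C)C(C)(C)C)CC1=C(O[Si](C(C)C)(C(C)C)C(C)C)C=C(OC)C(CC=C(C)C)C1=O | intermediate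
20 | 2-[(2R)-2-(tert-butyldimethylsilyloxy)-3-methylbut-3-en-1-yl]-5-methoxy-6-(3-methylbut-2-en-1-yl)-3-(triisopropylsilyloxy)phenol | C=C(C)[C@H](O[Si](C)(C)C(C)(C)C)Cc1c(O)c(CC=C(C)C)c(OC)cc1O[Si](C(C)C)(C(C)C)C(C)C | intermediate
21 | 1-methoxy-2-(3-methylbut-2-en-1-yl)-3-(tert-butyldimethylsilyloxy)-4-[(2R)-2-(tert-butyldimethylsilyloxy)-3-methylbut-3-en-1-yl]-5-(triisopropylsilyloxy)benzene | C=C(C)[C@H](O[Si](C)(C)C(C)(C)C)Cc1c(O[Si](C)(C)C(C)(C)C)c(CC=C(C)C)c(OC)cc1O[Si](C(C)C)(C(C)C)C(C)C | intermediate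
22 | 1-bromo-2-methoxy-3-(3-methylbut-2-en-1-yl)-4-(tert-butyldimethylsilyloxy)-5-[(2R)-2-(tert-butyldimethylsilyloxy)-3-methylbut-3-en-1-yl]-6-(triisopropylsilyloxy)benzene | C=C(C)[C@H](O[Si](C)(C)C(C)(C)C)Cc1c(O[Si](C)(C)C(C)(C)C)c(CC=C(C)C)c(OC)c(Br)c1O[Si](C(C)C)(C(C)C)C(C)C | intermediate
23 | 3,4-dihydroxyphenylacetic acid | OC(=O)Cc1ccc(O)c(O)c1 | starting material
24 | 2-(3,4-dihydroxyphenyl)-N-methoxy-N-methylacetamide | CON(C)C(=O)Cc1ccc(O)c(O)c1 | intermediate
25 | 2-[3,4-bis(tert-butyldimethylsilyloxy)phenyl]-N-methoxy-N-methylacetamide | CON(C)C(=O)Cc1ccc(O[Si](C)(C)C(C)(C)C)c(O[Si](C)(C)C(C)(C)C)c1 | intermediate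
26 | aryllithium from 22, lithium in place of bromine (not isolated) | C=C(C)[C@H](O[Si](C)(C)C(C)(C)C)Cc1c(O[Si](C)(C)C(C)(C)C)c(CC=C(C)C)c(OC)c([Li])c1O[Si](C(C)C)(C(C)C)C(C)C | intermediate
27 | 1-{3-[(2R)-2-(tert-butyldimethylsilyloxy)-3-methylbut-3-en-1-yl]-4-(tert-butyldimethylsilyloxy)-6-methoxy-5-(3-methylbut-2-en-1-yl)-2-(triisopropylsilyloxy)phenyl}-2-[3,4-bis(tert-butyldimethylsilyloxy)phenyl]ethan-1-one | C=C(C)[C@H](O[Si](C)(C)C(C)(C)C)Cc1c(O[Si](C)(C)C(C)(C)C)c(CC=C(C)C)c(OC)c(C(=O)Cc2ccc(O[Si](C)(C)C(C)(C)C)c(O[Si](C)(C)C(C)(C)C)c2)c1O[Si](C(C)C)(C(C)C)C(C)C | intermediate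
28 | (2E)-1-{3-[(2R)-2-(tert-butyldimethylsilyloxy)-3-methylbut-3-en-1-yl]-4-(tert-butyldimethylsilyloxy)-6-methoxy-5-(3-methylbut-2-en-1-yl)-2-(triisopropylsilyloxy)phenyl}-2-[3,4-bis(tert-butyldimethylsilyloxy)phenyl]-3-(dimethylamino)prop-2-en-1-one | C=C(C)[C@H](O[Si](C)(C)C(C)(C)C)Cc1c(O[Si](C)(C)C(C)(C)C)c(CC=C(C)C)c(OC)c(C(=O)/C(=C/N(C)C)c2ccc(O[Si](C)(C)C(C)(C)C)c(O[Si](C)(C)C(C)(C)C)c2)c1O[Si](C(C)C)(C(C)C)C(C)C | intermediate
29 | (2E)-1-{2,4-dihydroxy-3-[(2R)-2-hydroxy-3-methylbut-3-en-1-yl]-6-methoxy-5-(3-methylbut-2-en-1-yl)phenyl}-2-(3,4-dihydroxyphenyl)-3-(dimethylamino)prop-2-en-1-one (not isolated) | C=C(C)[C@H](O)Cc1c(O)c(CC=C(C)C)c(OC)c(C(=O)/C(=C/N(C)C)c2ccc(O)c(O)c2)c1O | intermediate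
30 | 3-(3,4-dihydroxyphenyl)-7-hydroxy-8-[(2R)-2-hydroxy-3-methylbut-3-en-1-yl]-5-methoxy-6-(3-methylbut-2-en-1-yl)-4H-chromen-4-one | C=C(C)[C@H](O)Cc1c(O)c(CC=C(C)C)c(OC)c2c(=O)c(-c3ccc(O)c(O)c3)coc12 | intermediate
31 | 3-(3,4-dihydroxyphenyl)-5,7-dihydroxy-8-[(2R)-2-hydroxy-3-methylbut-3-en-1-yl]-6-(3-methylbut-2-en-1-yl)-4H-chromen-4-one | C=C(C)[C@H](O)Cc1c(O)c(CC=C(C)C)c(O)c2c(=O)c(-c3ccc(O)c(O)c3)coc12 | target

Total step count: 15. Longest linear sequence: 10 steps (steps 4, 5, 6, 7, 8, 9, 12, 13, 14, 15).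

Steps most likely to fail

Step 7. The four-electron opening of the vinylogous-ester cyclobutenone may need temperatures at which the siloxyalkyne drifts into a silylketene by 1,3-silyl shift and the vinylketene self-condenses, so that the [2+2] never becomes the main pathway. The fallback sets out from siloxyalkyne 15 and rejoins the route at 20; it makes the same vinylketene 16 at room temperature by 1,4-dehydrochlorination instead of ring opening. Commercial methyl acetoacetate is converted into its dianion (NaH, then n-BuLi, THF, 0 °C) and alkylated with prenyl bromide to give methyl 7-methyl-3-oxooct-6-enoate F1. Trimethyl orthoformate with catalytic H2SO4 in methanol gives methyl (2E)-3-methoxy-7-methylocta-2,6-dienoate F2, and KOH in aqueous methanol gives (2E)-3-methoxy-7-methylocta-2,6-dienoic acid F3. Oxalyl chloride gives (2E)-3-methoxy-7-methylocta-2,6-dienoyl chloride F4, which is added slowly to Et3N and 15 in CH2Cl2 at rt, so that 16 is trapped as it forms to give 17. Brief warming in toluene at 80 °C should then carry 17 through 18 and 19 to 20.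

Step 12. Proton transfer from the acidic benzylic methylene of the amide to the hindered aryllithium may outrun carbonyl addition, so that the protonated arene 21 is returned. The fallback sets out from 22 and 25 and rejoins at 27; it moves the coupling to the aldehyde oxidation level with a weakly basic organocerium. Amide 25 is reduced with i-Bu2AlH (THF, −78 °C) to 2-[3,4-bis(tert-butyldimethylsilyloxy)phenyl]acetaldehyde F5. Aryllithium 26, generated from 22 as before, is transmetallated with anhydrous CeCl3 (THF, −78 °C) and added to F5 to give 1-{3-[(2R)-2-(tert-butyldimethylsilyloxy)-3-methylbut-3-en-1-yl]-4-(tert-butyldimethylsilyloxy)-6-methoxy-5-(3-methylbut-2-en-1-yl)-2-(triisopropylsilyloxy)phenyl}-2-[3,4-bis(tert-butyldimethylsilyloxy)phenyl]ethan-1-ol F6 as a mixture of carbinol epimers. Dess–Martin periodinane (NaHCO3, CH2Cl2) oxidises F6 to deoxybenzoin 27.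

Step 15. Hydrogen iodide formed from the free phenols and MgI2 may add across the prenyl and isopropenyl groups, or cyclise them onto the neighbouring hydroxyls, faster than the methyl group is removed. The fallback sets out from 30 and rejoins at 31; it masks every hydroxyl before the demethylation, so that no acid can form and no internal oxygen nucleophile is available. Persilylation of 30 (t-BuMe2SiOTf, 2,6-lutidine, CH2Cl2) gives 3-[3,4-bis(tert-butyldimethylsilyloxy)phenyl]-7-(tert-butyldimethylsilyloxy)-8-[(2R)-2-(tert-butyldimethylsilyloxy)-3-methylbut-3-en-1-yl]-5-methoxy-6-(3-methylbut-2-en-1-yl)-4H-chromen-4-one F7. MgI2·OEt2 in THF then removes the 5-O-methyl group to give 3-[3,4-bis(tert-butyldimethylsilyloxy)phenyl]-7-(tert-butyldimethylsilyloxy)-8-[(2R)-2-(tert-butyldimethylsilyloxy)-3-methylbut-3-en-1-yl]-5-hydroxy-6-(3-methylbut-2-en-1-yl)-4H-chromen-4-one F8. Bu4NF buffered with AcOH in THF removes the four silyl groups to give 31.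

Further compounds
F1 | step 7 | methyl 7-methyl-3-oxooct-6-enoate | COC(=O)CC(=O)CCC=C(C)C
F2 | step 7 | methyl (2E)-3-methoxy-7-methylocta-2,6-dienoate | COC(=O)/C=C(/OC)CCC=C(C)C
F3 | step 7 | (2E)-3-methoxy-7-methylocta-2,6-dienoic acid | OC(=O)/C=C(/OC)CCC=C(C)C
F4 | step 7 | (2E)-3-methoxy-7-methylocta-2,6-dienoyl chloride | ClC(=O)/C=C(/OC)CCC=C(C)C
F5 | step 12 | 2-[3,4-bis(tert-butyldimethylsilyloxy)phenyl]acetaldehyde | O=CCc1ccc(O[Si](C)(C)C(C)(C)C)c(O[Si](C)(C)C(C)(C)C)c1
F6 | step 12 | 1-{3-[(2R)-2-(tert-butyldimethylsilyloxy)-3-methylbut-3-en-1-yl]-4-(tert-butyldimethylsilyloxy)-6-methoxy-5-(3-methylbut-2-en-1-yl)-2-(triisopropylsilyloxy)phenyl}-2-[3,4-bis(tert-butyldimethylsilyloxy)phenyl]ethan-1-ol (carbinol epimers) | C=C(C)[C@H](O[Si](C)(C)C(C)(C)C)Cc1c(O[Si](C)(C)C(C)(C)C)c(CC=C(C)C)c(OC)c(C(O)Cc2ccc(O[Si](C)(C)C(C)(C)C)c(O[Si](C)(C)C(C)(C)C)c2)c1O[Si](C(C)C)(C(C)C)C(C)C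
F7 | step 15 | 3-[3,4-bis(tert-butyldimethylsilyloxy)phenyl]-7-(tert-butyldimethylsilyloxy)-8-[(2R)-2-(tert-butyldimethylsilyloxy)-3-methylbut-3-en-1-yl]-5-methoxy-6-(3-methylbut-2-en-1-yl)-4H-chromen-4-one | C=C(C)[C@H](O[Si](C)(C)C(C)(C)C)Cc1c(O[Si](C)(C)C(C)(C)C)c(CC=C(C)C)c(OC)c2c(=O)c(-c3ccc(O[Si](C)(C)C(C)(C)C)c(O[Si](C)(C)C(C)(C)C)c3)coc12
F8 | step 15 | 3-[3,4-bis(tert-butyldimethylsilyloxy)phenyl]-7-(tert-butyldimethylsilyloxy)-8-[(2R)-2-(tert-butyldimethylsilyloxy)-3-methylbut-3-en-1-yl]-5-hydroxy-6-(3-methylbut-2-en-1-yl)-4H-chromen-4-one | C=C(C)[C@H](O[Si](C)(C)C(C)(C)C)Cc1c(O[Si](C)(C)C(C)(C)C)c(CC=C(C)C)c(O)c2c(=O)c(-c3ccc(O[Si](C)(C)C(C)(C)C)c(O[Si](C)(C)C(C)(C)C)c3)coc12
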